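The route rests on opening ring A at C4–C5. Because C6 carries oxygen, the ring-fusion carbon C5 is the α-carbon of a C6 ketone, and C4, bonded only to C3, C5 and C15, is a latent methyl ketone; both are tethered through the quaternary C10. A base-mediated aldol condensation of (3R)-3-methyl-3-(4-oxopentyl)-6-isopropylcyclohexanone, used as its C7 epimer mixture, forms C4–C5, closes ring A as the tetrasubstituted C4=C5 enone and lets C7 equilibrate to the equatorial isopropyl epimer in one operation. C10 is set beforehand by an enantioselective Grignard conjugate addition to piperitone; afterwards photodeconjugation moves the alkene to C4=C15 and restores H-5, and a thermodynamic ketone reduction and acylation complete the coumarate.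

Key step: step 3

Remarks on the chemistry (assumptions):
- Eudesmane numbering is used throughout: C1–C3 are the ring A methylenes, C4 bears C15, C5 is the ring-fusion CH, C6 bears oxygen, C7 bears the isopropyl group, and C10 bears C14.
- Piperitone may be used in any enantiomeric composition, because its stereocentre (C7) is equilibrated in step 3.
- The antipode of the imidazolinium salt in step 1 is the one that a test run shows to give the R quaternary centre.
- The C4 ketone is carried through step 1 as a terminal alkene, so the Grignard reagent is a plain primary alkyl reagent that can be made and used in Et2O.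

Step 1
Reactants: 1 piperitone; 2 5-bromopent-1-ene
Product: 5 (3R)-3-methyl-3-(pent-4-en-1-yl)-6-(propan-2-yl)cyclohexan-1-one (mixture of C6 epimers), via pent-4-en-1-ylmagnesium bromide 3 (not isolated), via bromomagnesium enolate 4 (not isolated)
Conditions: 2, Mg, Et2O, rt; Cu(OTf)2 (3 mol %), enantiopure 1-mesityl-3-(1-hydroxy-4-methylpentan-2-yl)-4,5-dihydroimidazolium hexafluorophosphate (4 mol %), 3 (1.5 equiv), 1, Et2O, −30 to 0 °C; 1 M HCl
Reagents that add atoms: none
Why: Copper-catalysed asymmetric conjugate addition of a primary alkyl Grignard reagent in Et2O to a β-methylcyclohexenone is an established route to quaternary centres, and the chiral carbene–copper species should choose the enone face so that C10 becomes R from either enantiomer of 1, because the isopropyl-bearing carbon lies in the enone plane, remote from the reacting carbon, and its configuration is equilibrated in step 3.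

Step 2
Reactants: 5 (3R)-3-methyl-3-(pent-4-en-1-yl)-6-(propan-2-yl)cyclohexan-1-one
Product: 6 (3R)-3-methyl-3-(4-oxopentyl)-6-(propan-2-yl)cyclohexan-1-one (mixture of C6 epimers; the aldol precursor)
Conditions: PdCl2 (10 mol %), CuCl (1 equiv), O2 (1 atm), DMF–H2O 7:1, rt
Reagents that add atoms: water, O
Why: The Tsuji–Wacker oxidation adds water to the palladium-bound terminal alkene with oxygen on the internal carbon, so C4 becomes the methyl ketone and C15 its methyl group, while the ring ketone and the quaternary C10 are untouched and no stereocentre is formed.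

Step 3
Reactants: 6 (3R)-3-methyl-3-(4-oxopentyl)-6-(propan-2-yl)cyclohexan-1-one
Product: 8 eudesm-4-en-6-one [(2S,4aR)-4a,8-dimethyl-2-(propan-2-yl)-3,4,4a,5,6,7-hexahydronaphthalen-1(2H)-one], via aldol adduct 7 (not isolated)
Conditions: KOH (2 equiv), MeOH, reflux, N2
Reagents that add atoms: none
Why: Hydroxide reversibly forms the C5=C6 enolate of the ring ketone, which adds to the C4 carbonyl to give aldol 7, and E1cB loss of water then fixes the C4–C5 bond as the tetrasubstituted C4=C5 enone. This is the classical base-mediated intramolecular aldol condensation of a 1,7-diketone to a 1-acylcyclohexene, here in fused form. Ring A closes in a 6-(enolexo)-exo-trig mode. The one stereocentre settled here is C7: it epimerises through the C6–C7 enolate, and since the C4=C5 bond holds C1 near the enone plane, ring B of 8 is confined to the chair with C14 axial, in which the isopropyl group is expected to take the equatorial position cis to C14 (7S); C10 is quaternary and inert. The selectivity required is which aldol becomes irreversible, and the substrate secures it: attack of C3 on C6 gives a bridged bicyclo[3.3.1] ketol that could dehydrate only to a bridgehead alkene, and closures from C7 or C15 would need eight-membered rings, so these revert and 8 is the only outlet.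

Step 4
Reactants: 8 eudesm-4-en-6-one
Product: 10 eudesm-4(15)-en-6-one [(2S,4aR,8aS)-4a-methyl-8-methylidene-2-(propan-2-yl)octahydronaphthalen-1(2H)-one], via photodienol 9 (not isolated)
Conditions: hν (350 nm, Pyrex), imidazole (0.2 equiv), degassed MeOH, rt
Reagents that add atoms: none
Why: This is the photodeconjugation (photoenolisation) of an α,β-unsaturated ketone, in which the excited s-cis enone passes a hydrogen from C15, the only γ-carbon cis to the carbonyl, to oxygen, and imidazole-mediated ketonisation of dienol 9 should protonate C5 on the α-face, opposite the axial C14 methyl, giving the trans ring fusion (5S), while light of 350 nm is absorbed far better by 8 than by the product.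

Step 5
Reactants: 10 eudesm-4(15)-en-6-one
Product: 12 junenol [(1S,2S,4aR,8aS)-4a-methyl-8-methylidene-2-(propan-2-yl)decahydronaphthalen-1-ol], via lithium alkoxide 11 (not isolated)
Conditions: Li (5 equiv), NH3 (l)–THF, t-BuOH (2 equiv), −78 °C, 10 added last; NH4Cl
Reagents that add atoms: none
Why: Dissolving-metal reduction of a hindered cyclohexanone gives the thermodynamically preferred equatorial alcohol, so C6 should become S (6α-OH, cis to H-5 and H-7), whereas a hydride would enter anti to C14 and give the axial epimer; the isolated 1,1-disubstituted alkene is inert, and inverse addition at −78 °C consumes the ketone before base can move the alkene back into conjugation.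

Step 6
Reactants: 13 (E)-4-hydroxycinnamic acid
Product: 15 (E)-3-[4-(tert-butyldimethylsilyloxy)phenyl]prop-2-enoic acid, via bis-silyl derivative 14 (not isolated)
Conditions: TBSCl (2.3 equiv), imidazole (5 equiv), DMF, rt; then AcOH–THF–H2O 3:1:1, rt
Reagents that add atoms: tert-butyldimethylsilyl chloride (TBSCl), CC(C)(C)[Si](C)(C)Cl
Why: Silylation of both acidic OH groups followed by selective hydrolysis of the much more labile silyl ester is standard protecting-group chemistry that leaves the phenol masked as its aryl silyl ether and the E alkene untouched.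

Step 7
Reactants: 12 junenol; 15 (E)-3-[4-(tert-butyldimethylsilyloxy)phenyl]prop-2-enoic acid
Product: 16 (1S,2S,4aR,8aS)-4a-methyl-8-methylidene-2-(propan-2-yl)decahydronaphthalen-1-yl (E)-3-[4-(tert-butyldimethylsilyloxy)phenyl]prop-2-enoate
Conditions: 15 (1.5 equiv), DCC (1.6 equiv), 4-(dimethylamino)pyridine (1 equiv), CH2Cl2, 0 °C to rt
Reagents that add atoms: none
Why: Steglich esterification (carbodiimide activation and acyl transfer through the N-acylpyridinium ion) should acylate the equatorial secondary alcohol with retention at C6 under neutral conditions that spare the exocyclic alkene and the aryl silyl ether.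

Step 8
Reactants: 16 silyl-protected coumarate
Product: 17 (1S,2S,4aR,8aS)-4a-methyl-8-methylidene-2-(propan-2-yl)decahydronaphthalen-1-yl (E)-3-(4-hydroxyphenyl)prop-2-enoate (CNP0321375.1)
Conditions: Bu4NF (1.2 equiv), AcOH (1.2 equiv), THF, 0 °C
Reagents that add atoms: none
Why: Fluoride-mediated desilylation cleaves the aryl silyl ether through Si–F bond formation within minutes, and the acetic acid buffer keeps the phenoxide from attacking the cinnamate, so the ester, the E alkene and all four stereocentres should be unchanged.

Compound list
1 | piperitone, 3-methyl-6-(propan-2-yl)cyclohex-2-en-1-one (racemic or scalemic) | CC1=CC(=O)C(C(C)C)CC1 | starting material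
2 | 5-bromopent-1-ene | C=CCCCBr | starting material
3 | pent-4-en-1-ylmagnesium bromide | C=CCCC[Mg]Br | intermediate
4 | bromomagnesium (3R)-3-methyl-3-(pent-4-en-1-yl)-6-(propan-2-yl)cyclohex-1-en-1-olate (C6 epimers) | C=CCCC[C@]1(C)CCC(C(C)C)C(O[Mg]Br)=C1 | intermediate
5 | (3R)-3-methyl-3-(pent-4-en-1-yl)-6-(propan-2-yl)cyclohexan-1-one (C6 epimers) | C=CCCC[C@]1(C)CCC(C(C)C)C(=O)C1 | intermediate
6 | (3R)-3-methyl-3-(4-oxopentyl)-6-(propan-2-yl)cyclohexan-1-one (C6 epimers; C6 of the ring is C7 of the eudesmane) | CC(=O)CCC[C@]1(C)CCC(C(C)C)C(=O)C1 | intermediate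
7 | (4aR)-8-hydroxy-4a,8-dimethyl-2-(propan-2-yl)octahydronaphthalen-1(2H)-one (aldol adduct, stereoisomer mixture at the other centres) | CC1(O)CCC[C@]2(C)CCC(C(C)C)C(=O)C12 | intermediate
8 | eudesm-4-en-6-one, (2S,4aR)-4a,8-dimethyl-2-(propan-2-yl)-3,4,4a,5,6,7-hexahydronaphthalen-1(2H)-one | CC1=C2C(=O)[C@H](C(C)C)CC[C@@]2(C)CCC1 | intermediate
9 | (2S,4aR)-4a-methyl-8-methylidene-2-(propan-2-yl)-2,3,4,4a,5,6,7,8-octahydronaphthalen-1-ol (photodienol) | C=C1CCC[C@]2(C)CC[C@@H](C(C)C)C(O)=C12 | intermediate
10 | eudesm-4(15)-en-6-one, (2S,4aR,8aS)-4a-methyl-8-methylidene-2-(propan-2-yl)octahydronaphthalen-1(2H)-one (5α-H) | C=C1CCC[C@]2(C)CC[C@@H](C(C)C)C(=O)[C@@H]12 | intermediate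
11 | lithium (1S,2S,4aR,8aS)-4a-methyl-8-methylidene-2-(propan-2-yl)decahydronaphthalen-1-olate | C=C1CCC[C@]2(C)CC[C@@H](C(C)C)[C@H](O[Li])[C@@H]12 | intermediate
12 | junenol, (1S,2S,4aR,8aS)-4a-methyl-8-methylidene-2-(propan-2-yl)decahydronaphthalen-1-ol (6α-OH) | C=C1CCC[C@]2(C)CC[C@@H](C(C)C)[C@H](O)[C@@H]12 | intermediate
13 | (E)-4-hydroxycinnamic acid | O=C(O)/C=C/c1ccc(O)cc1 | starting material
14 | tert-butyldimethylsilyl (E)-3-[4-(tert-butyldimethylsilyloxy)phenyl]prop-2-enoate | CC(C)(C)[Si](C)(C)OC(=O)/C=C/c1ccc(O[Si](C)(C)C(C)(C)C)cc1 | intermediate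
15 | (E)-3-[4-(tert-butyldimethylsilyloxy)phenyl]prop-2-enoic acid | O=C(O)/C=C/c1ccc(O[Si](C)(C)C(C)(C)C)cc1 | intermediate
16 | (1S,2S,4aR,8aS)-4a-methyl-8-methylidene-2-(propan-2-yl)decahydronaphthalen-1-yl (E)-3-[4-(tert-butyldimethylsilyloxy)phenyl]prop-2-enoate | C=C1CCC[C@]2(C)CC[C@@H](C(C)C)[C@H](OC(=O)/C=C/c3ccc(O[Si](C)(C)C(C)(C)C)cc3)[C@@H]12 | intermediate
17 | (1S,2S,4aR,8aS)-4a-methyl-8-methylidene-2-(propan-2-yl)decahydronaphthalen-1-yl (E)-3-(4-hydroxyphenyl)prop-2-enoate | C=C1CCC[C@]2(C)CC[C@@H](C(C)C)[C@H](OC(=O)/C=C/c3ccc(O)cc3)[C@@H]12 | target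

Total step count: 8. Longest linear sequence: 7 steps (steps 1, 2, 3, 4, 5, 7, 8); step 6 prepares the acid fragment.

Steps most likely to fail

Step 1. Catalyst control may be eroded where the resident stereocentre of one enantiomer of 1 opposes the ligand (mismatched pairing), which would lower the enantiopurity at C10. Addition to the α′-branched trisubstituted enone may also be slow, letting 1,2-addition or enolisation compete. The fallback sets out from Grignard reagent 3 and comes back at 5; it builds the quaternary centre on an achiral enone and adds the isopropyl group afterwards. The same Cu(OTf)2/imidazolinium catalyst would add 3 to 3-methylcyclohex-2-en-1-one F1 to give (R)-3-methyl-3-(pent-4-en-1-yl)cyclohexan-1-one F2. Kinetic deprotonation with LiN(iPr)2 at the methylene remote from the quaternary carbon and addition to acetone (ZnCl2, −78 °C) would give (3R)-6-(2-hydroxypropan-2-yl)-3-methyl-3-(pent-4-en-1-yl)cyclohexan-1-one F3. TsOH-catalysed dehydration in hot toluene would give (3R)-3-methyl-3-(pent-4-en-1-yl)-6-(propan-2-ylidene)cyclohexan-1-one F4. Li in NH3 would then reduce only the conjugated alkene and, after NH4Cl, deliver 5 as its C6 epimer mixture.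

Step 3. Equilibration at C7 may stop at a mixture in which the axial-isopropyl epimer is significantly populated, because an equatorial isopropyl group eclipses the C6 carbonyl; closure at the neopentyl C5 may also be slow and call for longer heating. The fallback sets out from 8 as obtained, in admixture with its C7 epimer (2R,4aR)-4a,8-dimethyl-2-(propan-2-yl)-3,4,4a,5,6,7-hexahydronaphthalen-1(2H)-one F5, and comes back at 8; it replaces thermodynamic by kinetic control. LiN(iPr)2 at −78 °C would remove H-7 (α′-deprotonation) to give the cross-conjugated lithium dienolate F6. A hindered proton source (2,6-di-tert-butyl-4-methylphenol, −78 °C) should then deliver hydrogen axially to the α-face of C7, anti to C14, giving the 7S epimer 8.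

Step 4. Over-irradiation may drive the β,γ-unsaturated ketone into 1,3-acyl migration, the dienol may return thermally to 8 faster than it is protonated at C5, or protonation may take place on the β-face and give the cis ring fusion. The fallback sets out from 8 and comes back at 10; it is a ground-state deconjugation through the dienolate. KOtBu in t-BuOH would convert 8 into the potassium dienolate F7 by removal of a C15 hydrogen, the γ-position on the side of the metal-bound oxygen. Inverse quench into cold aqueous AcOH should then protonate C5 kinetically from the α-face. Any 3-ene isomer would be removed on AgNO3-impregnated silica.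

Further compounds
F1 | step 1 | 3-methylcyclohex-2-en-1-one | CC1=CC(=O)CCC1
F2 | step 1 | (R)-3-methyl-3-(pent-4-en-1-yl)cyclohexan-1-one | C=CCCC[C@]1(C)CCCC(=O)C1
F3 | step 1 | (3R)-6-(2-hydroxypropan-2-yl)-3-methyl-3-(pent-4-en-1-yl)cyclohexan-1-one (C6 epimers) | C=CCCC[C@]1(C)CCC(C(C)(C)O)C(=O)C1
F4 | step 1 | (3R)-3-methyl-3-(pent-4-en-1-yl)-6-(propan-2-ylidene)cyclohexan-1-one | C=CCCC[C@]1(C)CCC(=C(C)C)C(=O)C1
F5 | step 3 | (2R,4aR)-4a,8-dimethyl-2-(propan-2-yl)-3,4,4a,5,6,7-hexahydronaphthalen-1(2H)-one (C7 epimer of 8) | CC1=C2C(=O)[C@@H](C(C)C)CC[C@@]2(C)CCC1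
F6 | step 3 | lithium (4aR)-4a,8-dimethyl-2-(propan-2-yl)-4,4a,5,6-tetrahydro-3H-naphthalen-1-olate (cross-conjugated dienolate) | CC1=C2C(O[Li])=C(C(C)C)CC[C@@]2(C)CCC1
F7 | step 4 | potassium (2S,4aR)-4a-methyl-8-methylidene-2-(propan-2-yl)-2,3,4,4a,5,6,7,8-octahydronaphthalen-1-olate (extended dienolate) | C=C1CCC[C@]2(C)CC[C@@H](C(C)C)C([O-])=C12.[K+]
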